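**Retrosynthetic overview**
- Target ⇐ Pd(0) O‑deallylation ⇐ (E)‑selective Horner–Wadsworth–Emmons union of a (2S)‑flavan‑8‑carbaldehyde with an O‑allyl benzylphosphonate.
- Flavan aldehyde ⇐ invertive Mitsunobu closure of O1–C2 ⇐ Mg‑mediated ortho‑formylation of an (R)‑1,3‑diarylpropan‑1‑ol phenol.
- (R)‑Carbinol ⇐ ketoreductase reduction of the dihydrochalcone ⇐ Claisen–Schmidt condensation/hydrogenation from 2‑hydroxy‑4,6‑dimethoxybenzaldehyde and acetophenone.
- Phosphonate ⇐ 3,5‑dimethoxy‑4‑methylphenol (C–H borylation/oxidation of 2,6‑dimethoxytoluene), then formylation, allylation, reduction, phosphonylation.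
- Ring order: all three benzene rings are bought intact; the dihydropyran ring is the only ring formed (step 6).

Assumption: the target is (2S) as drawn; BnBr, allyl bromide, B2pin2, P(OEt)3 and paraformaldehyde are treated as reagents, not numbered building blocks; the enzyme is chosen by screening a commercial ketoreductase panel for the (R)‑selective hit.

**Step 1**
Reactants: 1 2‑hydroxy‑4,6‑dimethoxybenzaldehyde
Product: 2 2‑(benzyloxy)‑4,6‑dimethoxybenzaldehyde
Conditions: BnBr, K2CO3, DMF, 60 °C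
Reagents that add atoms: benzyl bromide, BrCc1ccccc1
Why: Williamson etherification masks the phenol, whose phenoxide would otherwise deactivate the aldehyde in the following aldol condensation.

**Step 2**
Reactants: 2 2‑(benzyloxy)‑4,6‑dimethoxybenzaldehyde; 3 acetophenone
Product: 4 (E)‑3‑[2‑(benzyloxy)‑4,6‑dimethoxyphenyl]‑1‑phenylprop‑2‑en‑1‑one
Conditions: KOH (aq.), EtOH, rt
Reagents that add atoms: none
Why: Claisen–Schmidt condensation of a non‑enolisable aldehyde with a methyl ketone gives the (E)‑chalcone under thermodynamic control.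

**Step 3**
Reactants: 4 (E)‑3‑[2‑(benzyloxy)‑4,6‑dimethoxyphenyl]‑1‑phenylprop‑2‑en‑1‑one
Product: 5 3‑(2‑hydroxy‑4,6‑dimethoxyphenyl)‑1‑phenylpropan‑1‑one
Conditions: H2 (1 atm, stopped after 2 equiv), 10% Pd/C, EtOAc, rt
Reagents that add atoms: none
Why: Catalytic hydrogenation saturates the enone C=C and hydrogenolyses the aryl benzyl ether, both much faster than reduction of the aryl ketone in neutral EtOAc.

**Step 4**
Reactants: 5 3‑(2‑hydroxy‑4,6‑dimethoxyphenyl)‑1‑phenylpropan‑1‑one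
Product: 6 (R)‑3‑(2‑hydroxy‑4,6‑dimethoxyphenyl)‑1‑phenylpropan‑1‑ol
Conditions: (R)‑selective ketoreductase (KRED), NADP+ (cat.), iPrOH, KPi buffer pH 7/DMSO, 30 °C
Reagents that add atoms: none
Why: Ketoreductase (NADPH‑dependent alcohol dehydrogenase) reduction with isopropanol recycling; an anti‑Prelog enzyme delivers hydride to the si face of the aryl ketone and sets the (R)‑carbinol, a 1,3‑diarylpropan‑1‑one substrate class with process‑scale KRED precedent.

**Step 5**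
Reactants: 6 (R)‑3‑(2‑hydroxy‑4,6‑dimethoxyphenyl)‑1‑phenylpropan‑1‑ol
Product: 8 2‑hydroxy‑3‑[(3R)‑3‑hydroxy‑3‑phenylpropyl]‑4,6‑dimethoxybenzaldehyde, via salicyl alcohol 7 (not isolated)
Conditions: MgCl2, Et3N, (CH2O)n, THF, reflux; then aq. citric acid
Reagents that add atoms: paraformaldehyde (as formaldehyde), C=O
Why: Casnati–Skattebøl ortho‑formylation proceeds through the magnesium phenoxide, so formaldehyde is delivered only to the single free ortho position (not the para site between the methoxy groups), and the hydroxymethyl intermediate is oxidised in situ by a second formaldehyde.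

**Step 6**
Reactants: 8 2‑hydroxy‑3‑[(3R)‑3‑hydroxy‑3‑phenylpropyl]‑4,6‑dimethoxybenzaldehyde
Product: 9 (2S)‑5,7‑dimethoxy‑2‑phenylchromane‑8‑carbaldehyde
Conditions: PPh3, DIAD, THF, 0 °C → rt
Reagents that add atoms: none
Why: Intramolecular Mitsunobu etherification; the acidic salicylaldehyde phenol displaces the activated benzylic carbinol by SN2 with inversion, converting (R)‑carbinol into the (2S)‑flavan.

**Step 7**
Reactants: 10 2,6‑dimethoxytoluene
Product: 11 2‑(3,5‑dimethoxy‑4‑methylphenyl)‑4,4,5,5‑tetramethyl‑1,3,2‑dioxaborolane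
Conditions: [Ir(OMe)(cod)]2 (1.5 mol %), dtbpy (3 mol %), B2pin2 (1.0 equiv), THF, 80 °C
Reagents that add atoms: bis(pinacolato)diboron, CC1(C)OB(OC1(C)C)B1OC(C)(C)C(C)(C)O1
Why: Sterically controlled Ir‑catalysed C–H borylation occurs only at the one ring position that has no ortho substituent.

**Step 8**
Reactants: 11 2‑(3,5‑dimethoxy‑4‑methylphenyl)‑4,4,5,5‑tetramethyl‑1,3,2‑dioxaborolane
Product: 12 3,5‑dimethoxy‑4‑methylphenol
Conditions: Oxone, acetone/H2O, rt
Reagents that add atoms: Oxone (potassium peroxymonosulfate), [K+].OOS(=O)(=O)[O-]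
Why: Oxidation of the aryl boronate (1,2‑aryl shift from boron to oxygen, then hydrolysis) gives the phenol ipso to boron.

**Step 9**
Reactants: 12 3,5‑dimethoxy‑4‑methylphenol
Product: 14 6‑hydroxy‑2,4‑dimethoxy‑3‑methylbenzaldehyde, via hydroxymethylphenol 13 (not isolated)
Conditions: MgCl2, Et3N, (CH2O)n, MeCN, reflux; then 1 M HCl
Reagents that add atoms: paraformaldehyde (as formaldehyde), C=O
Why: Casnati–Skattebøl ortho‑formylation; the two free ring positions are symmetry‑equivalent and both ortho to OH, so only one aldehyde can form.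

**Step 10**
Reactants: 14 6‑hydroxy‑2,4‑dimethoxy‑3‑methylbenzaldehyde
Product: 15 6‑(allyloxy)‑2,4‑dimethoxy‑3‑methylbenzaldehyde
Conditions: allyl bromide, K2CO3, DMF, 50 °C
Reagents that add atoms: allyl bromide, C=CCBr
Why: Williamson etherification installs a base‑stable phenol protecting group that can later be removed under neutral Pd(0) conditions, avoiding acid on the electron‑rich stilbene.

**Step 11**
Reactants: 15 6‑(allyloxy)‑2,4‑dimethoxy‑3‑methylbenzaldehyde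
Product: 16 [6‑(allyloxy)‑2,4‑dimethoxy‑3‑methylphenyl]methanol
Conditions: NaBH4, MeOH/THF, 0 °C
Reagents that add atoms: none
Why: Borohydride reduction of the aldehyde to the benzylic alcohol leaves the allyl ether and arene untouched.

**Step 12**
Reactants: 16 [6‑(allyloxy)‑2,4‑dimethoxy‑3‑methylphenyl]methanol
Product: 17 diethyl {[6‑(allyloxy)‑2,4‑dimethoxy‑3‑methylphenyl]methyl}phosphonate
Conditions: P(OEt)3 (3 equiv), ZnI2 (1.5 equiv), THF, reflux
Reagents that add atoms: triethyl phosphite, CCOP(OCC)OCC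
Why: ZnI2‑mediated one‑flask Arbuzov‑type phosphonylation converts the electron‑rich benzylic alcohol directly to the phosphonate without isolating the unstable trialkoxybenzyl halide.

**Step 13**
Reactants: 17 diethyl {[6‑(allyloxy)‑2,4‑dimethoxy‑3‑methylphenyl]methyl}phosphonate; 9 (2S)‑5,7‑dimethoxy‑2‑phenylchromane‑8‑carbaldehyde
Product: 18 (2S)‑8‑{(E)‑2‑[6‑(allyloxy)‑2,4‑dimethoxy‑3‑methylphenyl]vinyl}‑5,7‑dimethoxy‑2‑phenylchromane
Conditions: NaH, 15‑crown‑5, THF, 0 °C → rt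
Reagents that add atoms: none
Why: Horner–Wadsworth–Emmons olefination of the benzylphosphonate anion with the aryl aldehyde gives the (E)‑stilbene, and the non‑acidic C2–H stereocentre is untouched.

**Step 14**
Reactants: 18 (2S)‑8‑{(E)‑2‑[6‑(allyloxy)‑2,4‑dimethoxy‑3‑methylphenyl]vinyl}‑5,7‑dimethoxy‑2‑phenylchromane
Product: 19 2‑{(E)‑2‑[(2S)‑5,7‑dimethoxy‑2‑phenylchroman‑8‑yl]vinyl}‑3,5‑dimethoxy‑4‑methylphenol (CNP0000264.1)
Conditions: Pd(PPh3)4 (5 mol %), morpholine, THF, rt, Ar, dark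
Reagents that add atoms: none
Why: Tsuji–Trost deallylation (π‑allyl‑Pd trapped by morpholine) frees the phenol under neutral conditions that leave the stilbene, methyl ethers and flavan stereocentre intact.

**Compound list**
1 | 2‑hydroxy‑4,6‑dimethoxybenzaldehyde | COc1cc(O)c(C=O)c(OC)c1 | starting material
2 | 2‑(benzyloxy)‑4,6‑dimethoxybenzaldehyde | COc1cc(OCc2ccccc2)c(C=O)c(OC)c1 | intermediate
3 | acetophenone | CC(=O)c1ccccc1 | starting material
4 | (E)‑3‑[2‑(benzyloxy)‑4,6‑dimethoxyphenyl]‑1‑phenylprop‑2‑en‑1‑one | COc1cc(OCc2ccccc2)c(/C=C/C(=O)c2ccccc2)c(OC)c1 | intermediate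
5 | 3‑(2‑hydroxy‑4,6‑dimethoxyphenyl)‑1‑phenylpropan‑1‑one | COc1cc(O)c(CCC(=O)c2ccccc2)c(OC)c1 | intermediate
6 | (R)‑3‑(2‑hydroxy‑4,6‑dimethoxyphenyl)‑1‑phenylpropan‑1‑ol | COc1cc(O)c(CC[C@@H](O)c2ccccc2)c(OC)c1 | intermediate
7 | 2‑(hydroxymethyl)‑6‑[(3R)‑3‑hydroxy‑3‑phenylpropyl]‑3,5‑dimethoxyphenol | COc1cc(OC)c(CC[C@@H](O)c2ccccc2)c(O)c1CO | intermediate
8 | 2‑hydroxy‑3‑[(3R)‑3‑hydroxy‑3‑phenylpropyl]‑4,6‑dimethoxybenzaldehyde | COc1cc(OC)c(CC[C@@H](O)c2ccccc2)c(O)c1C=O | intermediate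
9 | (2S)‑5,7‑dimethoxy‑2‑phenylchromane‑8‑carbaldehyde | O=Cc1c(OC)cc(OC)c2c1O[C@H](c1ccccc1)CC2 | intermediate
10 | 2,6‑dimethoxytoluene | COc1cccc(OC)c1C | starting material
11 | 2‑(3,5‑dimethoxy‑4‑methylphenyl)‑4,4,5,5‑tetramethyl‑1,3,2‑dioxaborolane | COc1cc(B2OC(C)(C)C(C)(C)O2)cc(OC)c1C | intermediate
12 | 3,5‑dimethoxy‑4‑methylphenol | COc1cc(O)cc(OC)c1C | intermediate
13 | 2‑(hydroxymethyl)‑3,5‑dimethoxy‑4‑methylphenol | COc1cc(O)c(CO)c(OC)c1C | intermediate
14 | 6‑hydroxy‑2,4‑dimethoxy‑3‑methylbenzaldehyde | COc1cc(O)c(C=O)c(OC)c1C | intermediate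
15 | 6‑(allyloxy)‑2,4‑dimethoxy‑3‑methylbenzaldehyde | COc1cc(OCC=C)c(C=O)c(OC)c1C | intermediate
16 | [6‑(allyloxy)‑2,4‑dimethoxy‑3‑methylphenyl]methanol | COc1cc(OCC=C)c(CO)c(OC)c1C | intermediate
17 | diethyl {[6‑(allyloxy)‑2,4‑dimethoxy‑3‑methylphenyl]methyl}phosphonate | CCOP(=O)(Cc1c(OCC=C)cc(OC)c(C)c1OC)OCC | intermediate
18 | (2S)‑8‑{(E)‑2‑[6‑(allyloxy)‑2,4‑dimethoxy‑3‑methylphenyl]vinyl}‑5,7‑dimethoxy‑2‑phenylchromane | COc1cc(OCC=C)c(/C=C/c2c(OC)cc(OC)c3c2O[C@H](c2ccccc2)CC3)c(OC)c1C | intermediate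
19 | 2‑{(E)‑2‑[(2S)‑5,7‑dimethoxy‑2‑phenylchroman‑8‑yl]vinyl}‑3,5‑dimethoxy‑4‑methylphenol | COc1cc(O)c(/C=C/c2c(OC)cc(OC)c3c2O[C@H](c2ccccc2)CC3)c(OC)c1C | target

**Totals**
Total step count: 14. Longest linear sequence: 8 steps (steps 1–6, 13, 14; the branch 7–12, 13, 14 is also 8).

**Three steps most likely to fail**

Step 5 (ortho‑formylation in the presence of the free benzylic carbinol). The fallback sets out from 6 and returns at 9. Diol 6 is cyclised first under the Mitsunobu conditions of step 6 (PPh3, DIAD, THF) to (2S)‑5,7‑dimethoxy‑2‑phenylchromane F1. F1 is brominated with NBS (CH2Cl2, −40 °C), which is C8‑selective in 5,7‑dialkoxyflavans, to (2S)‑8‑bromo‑5,7‑dimethoxy‑2‑phenylchromane F2; the regiochemistry is confirmed by NOE. Br/Li exchange on F2 (n‑BuLi, THF, −78 °C) and a DMF quench give aldehyde 9.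

Step 12 (phosphonylation of a very electron‑rich benzylic alcohol that can self‑alkylate). The fallback sets out from 16 and returns at 18. Alcohol 16 is heated with PPh3·HBr in MeCN to give {[6‑(allyloxy)‑2,4‑dimethoxy‑3‑methylphenyl]methyl}triphenylphosphonium bromide F3. The ylide (LiHMDS, THF, −78 °C → rt) undergoes Wittig olefination with aldehyde 9 to give 18 together with (2S)‑8‑{(Z)‑2‑[6‑(allyloxy)‑2,4‑dimethoxy‑3‑methylphenyl]vinyl}‑5,7‑dimethoxy‑2‑phenylchromane F4. Catalytic I2 in heptane under light/reflux isomerises F4 so that the mixture converges on (E)‑18.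

Step 13 (HWE forming a tetra‑ortho‑substituted stilbene). The fallback sets out from 9 and 12 and returns at 19, bypassing steps 13 and 14. Aldehyde 9 undergoes a boron‑Wittig reaction with LiCH(Bpin)2 (from CH2(Bpin)2 and LiTMP, THF, 0 °C → rt) to give (2S)‑5,7‑dimethoxy‑2‑phenyl‑8‑[(E)‑2‑(4,4,5,5‑tetramethyl‑1,3,2‑dioxaborolan‑2‑yl)vinyl]chromane F5. Phenol 12 is mono‑iodinated (NIS, MeCN, 0 °C) at one of its two equivalent ortho positions to give 2‑iodo‑3,5‑dimethoxy‑4‑methylphenol F6. Stereoretentive Suzuki–Miyaura coupling of F5 with F6 (Pd(OAc)2/SPhos, K3PO4, dioxane/H2O, 80 °C) gives 19 directly.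

**Further compounds**
F1 | step 5 | (2S)‑5,7‑dimethoxy‑2‑phenylchromane | c1c(OC)cc(OC)c2c1O[C@H](c1ccccc1)CC2
F2 | step 5 | (2S)‑8‑bromo‑5,7‑dimethoxy‑2‑phenylchromane | Brc1c(OC)cc(OC)c2c1O[C@H](c1ccccc1)CC2
F3 | step 12 | {[6‑(allyloxy)‑2,4‑dimethoxy‑3‑methylphenyl]methyl}triphenylphosphonium bromide | COc1cc(OCC=C)c(C[P+](c2ccccc2)(c2ccccc2)c2ccccc2)c(OC)c1C.[Br-]
F4 | step 12 | (2S)‑8‑{(Z)‑2‑[6‑(allyloxy)‑2,4‑dimethoxy‑3‑methylphenyl]vinyl}‑5,7‑dimethoxy‑2‑phenylchromane | COc1cc(OCC=C)c(/C=C\c2c(OC)cc(OC)c3c2O[C@H](c2ccccc2)CC3)c(OC)c1C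
F5 | step 13 | (2S)‑5,7‑dimethoxy‑2‑phenyl‑8‑[(E)‑2‑(4,4,5,5‑tetramethyl‑1,3,2‑dioxaborolan‑2‑yl)vinyl]chromane | CC1(C)OB(/C=C/c2c(OC)cc(OC)c3c2O[C@H](c2ccccc2)CC3)OC1(C)C
F6 | step 13 | 2‑iodo‑3,5‑dimethoxy‑4‑methylphenol | COc1cc(O)c(I)c(OC)c1C
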